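**Retrosynthetic overview**
1. Ring labels: ring A is the benzene ring fused to the seven-membered ring and to the (2S,3S)-dihydrofuran; ring B is the benzene ring fused to the seven-membered ring and to the (2R,3R)-dihydrofuran. Last comes a sevenfold O-dealkylation; before it the seven-membered carbocycle is closed by gold-catalysed 7-endo hydroarylation of a ring-A aryl alkyne by ring B.
2. The dihydrofuran on ring A comes from a rhodium-carbene C–H insertion on a diaryl ketone hydrazone (antipodal catalyst); the ketone joins a ring-B aryllithium to a ring-A aldehyde.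
3. Key disconnection: the C2–C3 bond of the dihydrofuran on ring B (C2 carries the 4-oxygenated phenyl group, C3 the 3,5-dioxygenated phenyl group), made by enantioselective 1,5 C–H insertion of a donor/donor rhodium carbene generated from a flat, achiral benzophenone hydrazone.
4. Enabling feature: the O–CH2–aryl unit of a 4-methoxybenzyl ether on the ring-B carbon ortho to the carbene-bearing carbon. Its benzylic, oxygen-activated C–H lies five atoms from the carbene carbon, so one of two identical protecting groups becomes C2 with its aryl group while its twin keeps protecting the ring-B phenol.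
5. Order of ring formation: dihydrofuran on ring B (step 5, trans after step 6), dihydrofuran on ring A (step 13, trans after step 14), seven-membered ring (step 16).

Key step: step 5

The enantiomers of Rh2(PTAD)4 (PTAD = (1-adamantyl)(N-phthalimido)acetate) used in these benzylic-ether insertions are those that give the (3R)-dihydrobenzofuran in step 5 and the (3S) one in step 13.

**Step 1**
Reactants: 1 4-bromo-2,6-difluorobenzaldehyde; 2 3,5-dimethoxyphenylmagnesium chloride
Product: 3 (4-bromo-2,6-difluorophenyl)(3,5-dimethoxyphenyl)methanol (racemic)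
Conditions: THF, −78 → 0 °C; aq. HCl (1 M)
Reagents that add atoms: none
Why: Grignard 1,2-addition to the aldehyde should outrun substitution of the ortho fluorines and exchange at the bromide at low temperature; the racemic carbinol centre is destroyed in step 2.

**Step 2**
Reactants: 3 (4-bromo-2,6-difluorophenyl)(3,5-dimethoxyphenyl)methanol
Product: 4 (4-bromo-2,6-difluorophenyl)(3,5-dimethoxyphenyl)methanone
Conditions: Dess–Martin periodinane, CH2Cl2, rt
Reagents that add atoms: none
Why: Dess–Martin oxidation of a secondary diaryl carbinol to the ketone, with no other oxidisable group present.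

**Step 3**
Reactants: 4 (4-bromo-2,6-difluorophenyl)(3,5-dimethoxyphenyl)methanone; 5 4-methoxybenzyl alcohol
Product: 6 {4-bromo-2,6-bis[(4-methoxybenzyl)oxy]phenyl}(3,5-dimethoxyphenyl)methanone
Conditions: 5 (2.3 equiv), NaH (2.4 equiv), THF, 0 → 50 °C
Reagents that add atoms: none
Why: Double nucleophilic aromatic substitution (SNAr): both fluorines are ortho to the ketone, which stabilises the Meisenheimer adducts, and fluoride is by far the better leaving group, so the para bromide should survive.

**Step 4**
Reactants: 6 {4-bromo-2,6-bis[(4-methoxybenzyl)oxy]phenyl}(3,5-dimethoxyphenyl)methanone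
Product: 7 hydrazone of ketone 6
Conditions: N2H4·H2O (excess), AcOH (cat.), n-BuOH, 110 °C
Reagents that add atoms: hydrazine hydrate, NN.O
Why: Acid-catalysed hydrazone condensation of a non-enolisable diaryl ketone under forcing conditions; the ortho benzyloxy groups slow but should not block attack by the small nucleophile, and the bromide and benzyl ethers are inert.

**Step 5**
Reactants: 7 hydrazone of ketone 6
Product: 9 (2S,3R)-6-bromo-3-(3,5-dimethoxyphenyl)-4-[(4-methoxybenzyl)oxy]-2-(4-methoxyphenyl)-2,3-dihydro-1-benzofuran (2,3-cis), via diaryldiazomethane 8 (not isolated)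
Conditions: MnO2, CH2Cl2, 0 °C, then filtration; Rh2(PTAD)4 (1 mol %, whichever enantiomer leads to the 3R product), CH2Cl2, −40 °C → rt
Reagents that add atoms: none
Why: MnO2 dehydrogenates the hydrazone to diaryldiazomethane 8, Rh2(PTAD)4 expels N2 to give a donor/donor rhodium carbene, and the electrophilic carbene carbon takes the hydridic benzylic O–CH2 hydrogen of an ortho 4-methoxybenzyl ether through a five-centre transition state while the C2–C3 bond closes (asynchronous concerted insertion). The closest known reaction type is the enantioselective intramolecular 1,5 C–H insertion of donor/donor rhodium carbenes into benzyl aryl ethers, which gives 2,3-diaryl-2,3-dihydrobenzofurans. The five-membered oxygen ring closes in the 5-exo sense of a 1,5-insertion by C–C bond formation between the ether methylene carbon and the carbene carbon, the O–C2 and C3–aryl bonds being in place beforehand. C3 is set by the chiral carboxylate pocket of the catalyst, which selects one face of the carbene of an achiral substrate, and C2 should follow as cis because hydrogen transfer and C–C closure take place on the same face of the methylene group; the cis relation is corrected at C2 in step 6. The step needs insertion to outrun azine formation, carbene dimerisation and attack on arene rings: the two ortho ether groups are homotopic (either gives 9) and are held next to the twisted carbene, the 4-methoxy group and the ether oxygen make the C–H bond hydridic, and no other C–H or O–H bond lies five atoms from the carbene carbon.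

**Step 6**
Reactants: 9 cis-dihydrobenzofuran
Product: 10 (2R,3R)-6-bromo-3-(3,5-dimethoxyphenyl)-2-(4-methoxyphenyl)-2,3-dihydro-1-benzofuran-4-ol (2,3-trans)
Conditions: TFA, 1,3,5-trimethoxybenzene, CH2Cl2, 0 °C → rt
Reagents that add atoms: none
Why: TFA cleaves the remaining 4-methoxybenzyl ether by SN1 ionisation (cation trapped by trimethoxybenzene) and reversibly ionises the benzylic C2–O bond, so that reclosure should give the thermodynamically preferred 2,3-trans ring (acid-mediated epimerisation at C2) with C3 unchanged; ring B is still symmetric, so reclosure through either phenol oxygen gives the same compound.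

**Step 7**
Reactants: 10 trans-dihydrobenzofuranol
Product: 11 (2R,3R)-6-bromo-3-(3,5-dimethoxyphenyl)-4-isopropoxy-2-(4-methoxyphenyl)-2,3-dihydro-1-benzofuran
Conditions: 2-bromopropane, K2CO3, DMF, 60 °C
Reagents that add atoms: 2-bromopropane, CC(C)Br
Why: Williamson etherification of the phenol; the isopropyl ether protects it through the organolithium and carbene steps and later shields the neighbouring ring-B carbon in step 16.

**Step 8**
Reactants: 12 2-bromo-4,6-dimethoxybenzaldehyde
Product: 13 2-bromo-6-hydroxy-4-methoxybenzaldehyde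
Conditions: BCl3 (1.1 equiv), CH2Cl2, −78 → 0 °C; H2O
Reagents that add atoms: none
Why: Chelation-controlled demethylation: BCl3 should remove only the methoxy group ortho to the aldehyde through the six-membered boron chelate and leave the para methoxy group.

**Step 9**
Reactants: 13 2-bromo-6-hydroxy-4-methoxybenzaldehyde; 14 4-methoxybenzyl chloride
Product: 15 2-bromo-4-methoxy-6-[(4-methoxybenzyl)oxy]benzaldehyde
Conditions: K2CO3, DMF, rt
Reagents that add atoms: none
Why: Williamson etherification of the phenol with a reactive benzylic chloride under mild base, which leaves the aldehyde and the aryl bromide untouched.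

**Step 10**
Reactants: 11 isopropyl ether bromide; 15 2-bromo-4-methoxy-6-[(4-methoxybenzyl)oxy]benzaldehyde
Product: 17 {2-bromo-4-methoxy-6-[(4-methoxybenzyl)oxy]phenyl}[(2R,3R)-3-(3,5-dimethoxyphenyl)-4-isopropoxy-2-(4-methoxyphenyl)-2,3-dihydro-1-benzofuran-6-yl]methanol (both carbinol epimers), via aryllithium 16 (not isolated)
Conditions: n-BuLi, THF, −78 °C; then 15, −78 → −20 °C; H2O
Reagents that add atoms: none
Why: Bromine–lithium exchange at −78 °C should be faster than deprotonation of the benzylic methines, and 1,2-addition of the aryllithium to the aldehyde faster than exchange with its aryl bromide; the carbinol centre is destroyed in step 11.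

**Step 11**
Reactants: 17 diaryl carbinol
Product: 18 {2-bromo-4-methoxy-6-[(4-methoxybenzyl)oxy]phenyl}[(2R,3R)-3-(3,5-dimethoxyphenyl)-4-isopropoxy-2-(4-methoxyphenyl)-2,3-dihydro-1-benzofuran-6-yl]methanone
Conditions: Dess–Martin periodinane, CH2Cl2, rt
Reagents that add atoms: none
Why: Dess–Martin oxidation under neutral conditions, which should leave the acid-labile dihydrofuran and the benzyl ether intact.

**Step 12**
Reactants: 18 diaryl ketone
Product: 19 hydrazone of ketone 18
Conditions: N2H4·H2O (excess), AcOH (cat.), n-BuOH, 110 °C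
Reagents that add atoms: hydrazine hydrate, NN.O
Why: Hydrazone condensation as in step 4; only the ring-A side of the carbonyl is hindered, and the uncatalysed aryl bromide should not react with hydrazine.

**Step 13**
Reactants: 19 hydrazone of ketone 18
Product: 21 (2R,3S)-4-bromo-3-[(2R,3R)-3-(3,5-dimethoxyphenyl)-4-isopropoxy-2-(4-methoxyphenyl)-2,3-dihydro-1-benzofuran-6-yl]-6-methoxy-2-(4-methoxyphenyl)-2,3-dihydro-1-benzofuran (2,3-cis in the new ring), via diaryldiazomethane 20 (not isolated)
Conditions: MnO2, CH2Cl2, 0 °C, then filtration; Rh2(PTAD)4 (1 mol %, enantiomer as required for 3S in the new ring), CH2Cl2, −40 °C → rt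
Reagents that add atoms: none
Why: The same donor/donor rhodium-carbene 1,5 C–H insertion into the ortho 4-methoxybenzyl ether as in step 5, now with the enantiomeric catalyst; catalyst control should override the remote stereocentres and set the new C3 as (S), with C2 cis.

**Step 14**
Reactants: 21 cis compound
Product: 22 (2S,3S)-4-bromo-3-[(2R,3R)-3-(3,5-dimethoxyphenyl)-4-isopropoxy-2-(4-methoxyphenyl)-2,3-dihydro-1-benzofuran-6-yl]-6-methoxy-2-(4-methoxyphenyl)-2,3-dihydro-1-benzofuran (both rings 2,3-trans)
Conditions: TFA, CH2Cl2, 0 °C → rt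
Reagents that add atoms: none
Why: Acid-mediated epimerisation at C2 of the new ring through reversible benzylic C–O ionisation should give the trans isomer, C3 being untouched; the ring on ring B is already in its equilibrium trans form.

**Step 15**
Reactants: 22 all-trans aryl bromide; 23 4-ethynylanisole
Product: 24 (2S,3S)-3-[(2R,3R)-3-(3,5-dimethoxyphenyl)-4-isopropoxy-2-(4-methoxyphenyl)-2,3-dihydro-1-benzofuran-6-yl]-6-methoxy-2-(4-methoxyphenyl)-4-[(4-methoxyphenyl)ethynyl]-2,3-dihydro-1-benzofuran
Conditions: PdCl2(MeCN)2 (3 mol %), XPhos (9 mol %), Cs2CO3, MeCN, 80 °C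
Reagents that add atoms: none
Why: Copper-free Sonogashira coupling; the bulky electron-rich biaryl phosphine is chosen for the hindered, electron-rich aryl bromide, and no group in 22 is sensitive to carbonate base.

**Step 16**
Reactants: 24 diaryl alkyne
Product: 25 hexamethyl isopropyl ether of the target (seven-membered ring closed, alkene carbon bound to ring B carries the 4-methoxyphenyl group)
Conditions: Ph3PAuNTf2 (5 mol %), ClCH2CH2Cl, rt → 60 °C
Reagents that add atoms: none
Why: Intramolecular alkyne hydroarylation (7-endo-dig): cationic monovalent gold activates the alkyne, ring B attacks in a Friedel–Crafts manner and protodeauration follows; the 4-methoxyphenyl group polarises the alkyne so that its distal carbon should be attacked, and of the two free ortho carbons of ring B the one beside the tied-back dihydrofuran oxygen should react because the other is flanked by the isopropoxy group; no stereocentre is formed.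

**Step 17**
Reactants: 25 hexamethyl isopropyl ether
Product: 26 target heptaphenol
Conditions: BBr3 (excess), CH2Cl2, −78 °C → rt; H2O
Reagents that add atoms: none
Why: Lewis-acid ether cleavage with BBr3 should remove the six methyl groups and the isopropyl group at alkyl carbon, leaving the aryl–oxygen bonds of both dihydrofurans and all four stereocentres (both rings already in the thermodynamic trans arrangement) unchanged.

**Compound list**
1 | 4-bromo-2,6-difluorobenzaldehyde | O=Cc1c(F)cc(Br)cc1F | starting material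
2 | 3,5-dimethoxyphenylmagnesium chloride (THF solution) | COc1cc([Mg]Cl)cc(OC)c1 | starting material
3 | (4-bromo-2,6-difluorophenyl)(3,5-dimethoxyphenyl)methanol, racemic | COc1cc(cc(OC)c1)C(O)c1c(F)cc(Br)cc1F | intermediate
4 | (4-bromo-2,6-difluorophenyl)(3,5-dimethoxyphenyl)methanone | COc1cc(cc(OC)c1)C(=O)c1c(F)cc(Br)cc1F | intermediate
5 | 4-methoxybenzyl alcohol | COc1ccc(CO)cc1 | starting material
6 | {4-bromo-2,6-bis[(4-methoxybenzyl)oxy]phenyl}(3,5-dimethoxyphenyl)methanone | COc1ccc(COc2cc(Br)cc(OCc3ccc(OC)cc3)c2C(=O)c2cc(OC)cc(OC)c2)cc1 | intermediate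
7 | hydrazone of ketone 6 | COc1ccc(COc2cc(Br)cc(OCc3ccc(OC)cc3)c2C(=NN)c2cc(OC)cc(OC)c2)cc1 | intermediate
8 | 5-bromo-2-[diazo(3,5-dimethoxyphenyl)methyl]-1,3-bis[(4-methoxybenzyl)oxy]benzene | COc1ccc(COc2cc(Br)cc(OCc3ccc(OC)cc3)c2C(=[N+]=[N-])c2cc(OC)cc(OC)c2)cc1 | intermediate
9 | (2S,3R)-6-bromo-3-(3,5-dimethoxyphenyl)-4-[(4-methoxybenzyl)oxy]-2-(4-methoxyphenyl)-2,3-dihydro-1-benzofuran (cis) | Brc1cc(OCc3ccc(OC)cc3)c2c(c1)O[C@H](c1ccc(OC)cc1)[C@@H]2c1cc(OC)cc(OC)c1 | intermediate
10 | (2R,3R)-6-bromo-3-(3,5-dimethoxyphenyl)-2-(4-methoxyphenyl)-2,3-dihydro-1-benzofuran-4-ol (trans) | Brc1cc(O)c2c(c1)O[C@@H](c1ccc(OC)cc1)[C@@H]2c1cc(OC)cc(OC)c1 | intermediate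
11 | (2R,3R)-6-bromo-3-(3,5-dimethoxyphenyl)-4-isopropoxy-2-(4-methoxyphenyl)-2,3-dihydro-1-benzofuran | Brc1cc(OC(C)C)c2c(c1)O[C@@H](c1ccc(OC)cc1)[C@@H]2c1cc(OC)cc(OC)c1 | intermediate
12 | 2-bromo-4,6-dimethoxybenzaldehyde | COc1cc(Br)c(C=O)c(OC)c1 | starting material
13 | 2-bromo-6-hydroxy-4-methoxybenzaldehyde | COc1cc(O)c(C=O)c(Br)c1 | intermediate
14 | 4-methoxybenzyl chloride | COc1ccc(CCl)cc1 | starting material
15 | 2-bromo-4-methoxy-6-[(4-methoxybenzyl)oxy]benzaldehyde | COc1ccc(COc2cc(OC)cc(Br)c2C=O)cc1 | intermediate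
16 | [(2R,3R)-3-(3,5-dimethoxyphenyl)-4-isopropoxy-2-(4-methoxyphenyl)-2,3-dihydro-1-benzofuran-6-yl]lithium | [Li]c1cc(OC(C)C)c2c(c1)O[C@@H](c1ccc(OC)cc1)[C@@H]2c1cc(OC)cc(OC)c1 | intermediate
17 | {2-bromo-4-methoxy-6-[(4-methoxybenzyl)oxy]phenyl}[(2R,3R)-3-(3,5-dimethoxyphenyl)-4-isopropoxy-2-(4-methoxyphenyl)-2,3-dihydro-1-benzofuran-6-yl]methanol, both carbinol epimers | COc1ccc(COc2cc(OC)cc(Br)c2C(O)c2cc(OC(C)C)c3c(c2)O[C@@H](c2ccc(OC)cc2)[C@@H]3c2cc(OC)cc(OC)c2)cc1 | intermediate
18 | {2-bromo-4-methoxy-6-[(4-methoxybenzyl)oxy]phenyl}[(2R,3R)-3-(3,5-dimethoxyphenyl)-4-isopropoxy-2-(4-methoxyphenyl)-2,3-dihydro-1-benzofuran-6-yl]methanone | COc1ccc(COc2cc(OC)cc(Br)c2C(=O)c2cc(OC(C)C)c3c(c2)O[C@@H](c2ccc(OC)cc2)[C@@H]3c2cc(OC)cc(OC)c2)cc1 | intermediate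
19 | hydrazone of ketone 18 | COc1ccc(COc2cc(OC)cc(Br)c2C(=NN)c2cc(OC(C)C)c3c(c2)O[C@@H](c2ccc(OC)cc2)[C@@H]3c2cc(OC)cc(OC)c2)cc1 | intermediate
20 | diazo compound from hydrazone 19 (diaryldiazomethane) | COc1ccc(COc2cc(OC)cc(Br)c2C(=[N+]=[N-])c2cc(OC(C)C)c3c(c2)O[C@@H](c2ccc(OC)cc2)[C@@H]3c2cc(OC)cc(OC)c2)cc1 | intermediate
21 | (2R,3S)-4-bromo-3-[(2R,3R)-3-(3,5-dimethoxyphenyl)-4-isopropoxy-2-(4-methoxyphenyl)-2,3-dihydro-1-benzofuran-6-yl]-6-methoxy-2-(4-methoxyphenyl)-2,3-dihydro-1-benzofuran (new ring cis) | COc1cc2c(c(Br)c1)[C@H](c3cc(OC(C)C)c4c(c3)O[C@@H](c3ccc(OC)cc3)[C@@H]4c3cc(OC)cc(OC)c3)[C@H](c3ccc(OC)cc3)O2 | intermediate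
22 | (2S,3S)-4-bromo-3-[(2R,3R)-3-(3,5-dimethoxyphenyl)-4-isopropoxy-2-(4-methoxyphenyl)-2,3-dihydro-1-benzofuran-6-yl]-6-methoxy-2-(4-methoxyphenyl)-2,3-dihydro-1-benzofuran (both rings trans) | COc1cc2c(c(Br)c1)[C@H](c3cc(OC(C)C)c4c(c3)O[C@@H](c3ccc(OC)cc3)[C@@H]4c3cc(OC)cc(OC)c3)[C@@H](c3ccc(OC)cc3)O2 | intermediate
23 | 4-ethynylanisole | COc1ccc(C#C)cc1 | starting material
24 | (2S,3S)-3-[(2R,3R)-3-(3,5-dimethoxyphenyl)-4-isopropoxy-2-(4-methoxyphenyl)-2,3-dihydro-1-benzofuran-6-yl]-6-methoxy-2-(4-methoxyphenyl)-4-[(4-methoxyphenyl)ethynyl]-2,3-dihydro-1-benzofuran | COc1cc2c(c(C#Cc3ccc(OC)cc3)c1)[C@H](c3cc(OC(C)C)c4c(c3)O[C@@H](c3ccc(OC)cc3)[C@@H]4c3cc(OC)cc(OC)c3)[C@@H](c3ccc(OC)cc3)O2 | intermediate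
25 | hexamethyl isopropyl ether of the target: dibenzo-fused cycloheptatriene with a 4-methoxyphenyl group on the alkene carbon bound to ring B, (2S,3S)-2-(4-methoxyphenyl)dihydrofuran on ring A (its C3 is the bridging methine), (2R,3R)-2-(4-methoxyphenyl)-3-(3,5-dimethoxyphenyl)dihydrofuran on ring B, methoxy on ring A, isopropoxy on ring B | COc1ccc(C2=Cc3cc(OC)cc4c3[C@H](c3cc(OC(C)C)c5c(c32)O[C@@H](c2ccc(OC)cc2)[C@@H]5c2cc(OC)cc(OC)c2)[C@@H](c2ccc(OC)cc2)O4)cc1 | intermediate
26 | target heptaphenol (all seven ether groups of 25 as free OH; S,S at the dihydrofuran on ring A, R,R at the dihydrofuran on ring B) | Oc1ccc(C2=Cc3cc(O)cc4c3[C@H](c3cc(O)c5c(c32)O[C@@H](c2ccc(O)cc2)[C@@H]5c2cc(O)cc(O)c2)[C@@H](c2ccc(O)cc2)O4)cc1 | target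

**Step count and risks**
Total: 17 steps. Longest linear sequence: 15 steps (steps 1–7, then 10–17); steps 8–9 prepare the ring-A aldehyde.

Step 16 (seven-membered ring closure). What may go wrong: attack of ring B at the alkyne carbon nearer ring A (6-exo closure to a dihydroanthracene), or attack through the other free ortho carbon of ring B despite the isopropoxy shield. The fallback sets out from bromide 22 and rejoins at 25, with a cationic carbon that can only give the seven-membered ring. Heck coupling of 22 with 4-methoxystyrene (Pd(OAc)2, P(o-tol)3, K2CO3, DMF, 100 °C) should give the (E)-stilbene F1. Epoxidation with dimethyldioxirane (acetone, −20 °C) should give the trans-epoxide F2. BF3·OEt2 at −78 °C opens the epoxide at the carbon bearing the 4-methoxyphenyl group, and Friedel–Crafts alkylation by ring B closes the ring to the secondary alcohol F3. Dehydration with Burgess reagent (THF, 50 °C) should then give 25.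

Step 5 (key step). What may go wrong: insufficient facial selectivity of the insertion at the doubly ortho-substituted carbene, or erosion of the C3 configuration through elimination and re-addition during the acid-mediated cis-to-trans correction of step 6. The fallback sets out from ketone 6 and rejoins at phenol 10. A strong non-nucleophilic base (phosphazene base P4-t-Bu, toluene, 80 °C) deprotonates a benzylic ether methylene, and carbanion addition to the ketone followed by dehydration should give the 2,3-diarylbenzofuran F4. Ionic hydrogenation (Et3SiH, TFA), which also removes the remaining 4-methoxybenzyl ether, followed by equilibration in TFA alone, should give the racemic trans phenol F5. Esterification with (S)-naproxen chloride, separation of the diastereomeric esters by chromatography or crystallisation, and saponification (LiOH, THF/H2O) of the (2R,3R)-ester F6 should return enantiopure 10.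

Step 17 (global dealkylation). What may go wrong: acid-induced opening of the benzylic C2–O bonds of the dihydrofurans, cationic oligomerisation at the electron-rich cycloheptatriene, or incomplete sevenfold cleavage. The fallback sets out from 25 and rejoins at 26 without exposing the polyphenol to Lewis or protic acid. BCl3 (CH2Cl2, −78 °C) should remove only the isopropyl ether to give phenol F7. The six methyl ethers are then cleaved by SN2 demethylation with sodium ethanethiolate (DMF, 130 °C), and careful acidification should give 26.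

**Further compounds**
F1 | step 16 | (2S,3S)-3-[(2R,3R)-3-(3,5-dimethoxyphenyl)-4-isopropoxy-2-(4-methoxyphenyl)-2,3-dihydro-1-benzofuran-6-yl]-6-methoxy-2-(4-methoxyphenyl)-4-[(E)-2-(4-methoxyphenyl)ethenyl]-2,3-dihydro-1-benzofuran | COc1cc2c(c(/C=C/c3ccc(OC)cc3)c1)[C@H](c3cc(OC(C)C)c4c(c3)O[C@@H](c3ccc(OC)cc3)[C@@H]4c3cc(OC)cc(OC)c3)[C@@H](c3ccc(OC)cc3)O2
F2 | step 16 | trans-epoxide of stilbene F1 (both face isomers) | COc1cc2c(c(C5OC5c3ccc(OC)cc3)c1)[C@H](c3cc(OC(C)C)c4c(c3)O[C@@H](c3ccc(OC)cc3)[C@@H]4c3cc(OC)cc(OC)c3)[C@@H](c3ccc(OC)cc3)O2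
F3 | step 16 | ring-closed secondary alcohol (hydrate of the alkene of 25, hydroxyl on the carbon bound to ring A, isomers at the two new centres) | COc1ccc(C2C(O)c3cc(OC)cc4c3[C@H](c3cc(OC(C)C)c5c(c32)O[C@@H](c2ccc(OC)cc2)[C@@H]5c2cc(OC)cc(OC)c2)[C@@H](c2ccc(OC)cc2)O4)cc1
F4 | step 5 | 6-bromo-3-(3,5-dimethoxyphenyl)-4-[(4-methoxybenzyl)oxy]-2-(4-methoxyphenyl)-1-benzofuran | COc1ccc(COc2cc(Br)cc3oc(-c4ccc(OC)cc4)c(-c4cc(OC)cc(OC)c4)c23)cc1
F5 | step 5 | racemic trans-6-bromo-3-(3,5-dimethoxyphenyl)-2-(4-methoxyphenyl)-2,3-dihydro-1-benzofuran-4-ol | Brc1cc(O)c2c(c1)O[C@@H](c1ccc(OC)cc1)[C@@H]2c1cc(OC)cc(OC)c1.Brc1cc(O)c2c(c1)O[C@H](c1ccc(OC)cc1)[C@H]2c1cc(OC)cc(OC)c1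
F6 | step 5 | (S)-naproxen ester of (2R,3R)-phenol 10 | Brc1cc(OC(=O)[C@@H](C)c3ccc4cc(OC)ccc4c3)c2c(c1)O[C@@H](c1ccc(OC)cc1)[C@@H]2c1cc(OC)cc(OC)c1
F7 | step 17 | hexamethyl ether of the target with the ring-B hydroxyl free | COc1ccc(C2=Cc3cc(OC)cc4c3[C@H](c3cc(O)c5c(c32)O[C@@H](c2ccc(OC)cc2)[C@@H]5c2cc(OC)cc(OC)c2)[C@@H](c2ccc(OC)cc2)O4)cc1
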